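Start from the balance: in both earlier runs J and L together make up what has been fed, 59.5% of the J charged at 0.500 min in the larch run and 99.4% at 6.00 min in the oak run, so follow J and get L by subtraction.

common to all: D 6.8 mM

| run | J | remark | time |
|---|---|---|---|
| oak | 1.3 M (fed, over 50 s) | run made earlier; the fed solution adds 1.0 times the starting volume |  |
| larch | 3 M (fed, over 50 s) | run made earlier; the fed solution adds 1.0 times the starting volume |  |
| flask | 2.0 M (fed, over 50 s) | the fed solution adds 1.0 times the starting volume | 8.0 min |

- oak (time / min: J / %, L / %): 1.33: 85.2, 14.4; 2.50: 71.5, 28.8; 4.00: 60.1, 39.9; 5.00: 54.4, 46.5; 6.00: 49.9, 49.5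
- larch (time / min: J / %, L / %): 0.500: 57.4, 2.1; 1.50: 82.0, 18.1; 3.00: 65.5, 33.7; 5.00: 53.9, 45.6; 6.00: 51.0, 49.6

(standard deviation of a reading: 0.5 percentage points)

- concentration of J at 8.0 min, in M
- concentration of L at 8.0 min, in M

- amounts are per litre of the starting volume; all of the dose is in the solution fed
- percentages count the whole charge, also what has not yet gone in

Draw J in percent of the charge, a curve that oak and larch share within the scatter (54.4% against 53.9% at 5.00 min) although their charges differ, and take it for the flask too, whose D and feed are the same. It climbs steeply while the charge enters over 0.83 min, knees at the end of the feed, and then falls with a first-order constant that itself sinks: my reading is 0.150 min⁻¹ from 1.50 min to 3.00 min in larch and 0.0930 min⁻¹ from 4.00 min to 6.00 min in oak. Between the midpoints of these windows it decays at 0.173 min⁻¹, and the first window already lies below that decay constant, so the crossing where the activity starts dying faster than J goes comes earlier. Define the reach as the rate constant at a moment divided by its decay constant, the natural-log distance J can still fall.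

Where J meets L, near 6.00 min at 50.4% in the readings, I read the reach as 0.451, which on this decay puts the level J runs into at about 32.1%. For the flask at 8.0 min I reckon a reach of 0.319, and so put J at 44.2%. Over the doubled volume I reckon 0.442 M of J and 0.558 M of L.

The forecast, holding that “consumption is first order in J”, gave 0.437 M of J (0.42 M to 0.455 M) and 0.563 M of L, slightly less J than my reckoning.

The flask gives 0.451 M of J and 0.548 M of L, with J inside the forecast's range and close to its high end.

    X → Q (k = 0.00330 s⁻¹)
    J + X → L + X, rate k2*[X]*[J] (k = 1.10 M⁻¹ s⁻¹)
    J + D → Z (k = 0.0103 M⁻¹ s⁻¹)
    J + D → X + L (k = 0.122 M⁻¹ s⁻¹)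

At the asked time J in the flask has a half-life of 15 min by the making of L, longer than the 3.5 min of X by its loss to Q alone, and the ratio of the two, 0.229, is the reach of that moment. Carry my reach to the neighbour flask, the same flask read at 15 min: my reckoning shrinks it to 0.0948, which takes J from 45.1% to 36.0%, and the neighbour flask stands at 38.0%, which is 0.380 M.

The runs come from a simulation for substances that don't exist; scatter was added.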